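**Assumption:** the target has no stereocentre and no stereogenic double bond, so it is made as the single achiral compound drawn.

## Retrosynthetic overview

1. Target 10 ⇒ bis-MOM ether 9 by acetal cleavage of the 5- and 7-hydroxyls.
2. 9 ⇒ aryl 1,1-dimethylallyl ether 7 by aromatic Claisen shift; only C-3' is a free ortho carbon, so the prenyl group can land nowhere else.
3. 7 ⇒ 2'-bromoisoflavone 5 + 2-methylbut-3-en-2-ol 6 by the key C2'–O cross-coupling.
4. 5 ⇒ 4 ⇒ phloroglucinol 1 + 2-bromo-4,5-dimethoxyphenylacetic acid 2 + one carbon from DMF (deoxybenzoin route).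
5. Ring order: rings A and B are bought as benzenes; ring C (the pyranone) is the only ring made, in step 1, closed through its O1–C2 bond.

## Route

**Step 1**
Reactants: 1 phloroglucinol; 2 2-(2-bromo-4,5-dimethoxyphenyl)acetic acid
Product: 4 3-(2-bromo-4,5-dimethoxyphenyl)-5,7-dihydroxy-4H-chromen-4-one, via deoxybenzoin 3 (not isolated)
Conditions: BF3·Et2O (neat), 85 °C, 2 h; then DMF, MsCl, 50 → 80 °C, 2 h; aq NaOAc work-up
Reagents that add atoms: N,N-dimethylformamide, CN(C)C=O (gives C-2 and its hydrogen)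
Why: Friedel–Crafts C-acylation of the symmetric triol by the BF3-activated acid gives the deoxybenzoin, whose benzylic methylene is formylated by the Vilsmeier-type DMF/MsCl adduct; an ortho hydroxyl then closes ring C with loss of dimethylamine (one-pot deoxybenzoin isoflavone synthesis), and no stereocentre is formed.

**Step 2**
Reactants: 4 3-(2-bromo-4,5-dimethoxyphenyl)-5,7-dihydroxy-4H-chromen-4-one
Product: 5 3-(2-bromo-4,5-dimethoxyphenyl)-5,7-bis(methoxymethoxy)-4H-chromen-4-one
Conditions: NaH (2.6 equiv), MOMCl (3 equiv), DMF, 0 °C → rt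
Reagents that add atoms: chloromethyl methyl ether, COCCl
Why: Williamson-type O-alkylation of both phenoxides; NaH in DMF is used so that the hydrogen-bonded 5-OH also reacts, and the resulting acetals are inert to the alkoxide base of step 3.

**Step 3**
Reactants: 5 3-(2-bromo-4,5-dimethoxyphenyl)-5,7-bis(methoxymethoxy)-4H-chromen-4-one; 6 2-methylbut-3-en-2-ol
Product: 9 3-[2-hydroxy-4,5-dimethoxy-3-(3-methylbut-2-en-1-yl)phenyl]-5,7-bis(methoxymethoxy)-4H-chromen-4-one, via tert-allyl aryl ether 7 (not isolated), via ortho-dienone 8 (not isolated)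
Conditions: 6 (1.5 equiv), NaH (1.4 equiv), toluene, rt; then 5, Pd2(dba)3 (2.5 mol%), 2-di-tert-butylphosphino-2',4',6'-triisopropylbiphenyl (7 mol%), toluene, 80 °C, 4 h; then 120 °C (sealed), 6 h; aq NH4Cl
Reagents that add atoms: none
Why: Proposed new method: palladium-catalysed C–O cross-coupling of an aryl bromide with a tertiary allylic alkoxide, telescoped with an aromatic Claisen rearrangement, so that the bromide is replaced by OH and the neighbouring C–H by prenyl in one flask; the monoligated zerovalent palladium adds into the C2'–Br bond, bromide is exchanged for the sodium alkoxide, and C–O reductive elimination (helped by the ortho chromonyl group and not undercut by β-hydride elimination, since the alkoxide has no carbinol hydrogen) gives ether 7, which on heating undergoes a [3,3] shift to C-3' (C-1' is blocked) and tautomerises from dienone 8 to phenol 9 with no stereocentre retained; the closest known reactions are the palladium/bulky biarylphosphine coupling of aryl bromides with sodium tert-butoxide to aryl tert-butyl ethers and the thermal Claisen rearrangement of aryl 1,1-dimethylallyl ethers made by O-alkylation of phenols.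

**Step 4**
Reactants: 9 3-[2-hydroxy-4,5-dimethoxy-3-(3-methylbut-2-en-1-yl)phenyl]-5,7-bis(methoxymethoxy)-4H-chromen-4-one
Product: 10 2'-hydroxypiscerythrinetin, 5,7-dihydroxy-3-[2-hydroxy-4,5-dimethoxy-3-(3-methylbut-2-en-1-yl)phenyl]-4H-chromen-4-one
Conditions: 3 M aq HCl/MeOH (1:6), 45 °C, 3 h
Reagents that add atoms: none
Why: Acid-catalysed methanolysis of the two aryl methoxymethyl acetals (the 5-O-acetal is assisted by the neighbouring carbonyl); the mild temperature and short time are chosen to keep the ortho-prenylphenol from cyclising to a 2,2-dimethylchroman.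

## Compound list

1 | phloroglucinol (benzene-1,3,5-triol) | Oc1cc(O)cc(O)c1 | starting material
2 | 2-(2-bromo-4,5-dimethoxyphenyl)acetic acid | COc1cc(Br)c(CC(=O)O)cc1OC | starting material
3 | 2-(2-bromo-4,5-dimethoxyphenyl)-1-(2,4,6-trihydroxyphenyl)ethan-1-one (deoxybenzoin) | COc1cc(Br)c(CC(=O)c2c(O)cc(O)cc2O)cc1OC | intermediate
4 | 3-(2-bromo-4,5-dimethoxyphenyl)-5,7-dihydroxy-4H-chromen-4-one | COc1cc(Br)c(-c2coc3cc(O)cc(O)c3c2=O)cc1OC | intermediate
5 | 3-(2-bromo-4,5-dimethoxyphenyl)-5,7-bis(methoxymethoxy)-4H-chromen-4-one | COCOc1cc(OCOC)c2c(c1)occ(-c1cc(OC)c(OC)cc1Br)c2=O | intermediate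
6 | 2-methylbut-3-en-2-ol | C=CC(C)(C)O | starting material
7 | 3-[4,5-dimethoxy-2-(2-methylbut-3-en-2-yloxy)phenyl]-5,7-bis(methoxymethoxy)-4H-chromen-4-one (tert-allyl aryl ether) | COCOc1cc(OCOC)c2c(c1)occ(-c1cc(OC)c(OC)cc1OC(C)(C)C=C)c2=O | intermediate
8 | 3-[3,4-dimethoxy-5-(3-methylbut-2-en-1-yl)-6-oxocyclohexa-1,3-dien-1-yl]-5,7-bis(methoxymethoxy)-4H-chromen-4-one (ortho-dienone, racemic at the ring sp3 carbon, transient) | COCOc1cc(OCOC)c2c(c1)occ(C1=CC(OC)=C(OC)C(CC=C(C)C)C1=O)c2=O | intermediate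
9 | 3-[2-hydroxy-4,5-dimethoxy-3-(3-methylbut-2-en-1-yl)phenyl]-5,7-bis(methoxymethoxy)-4H-chromen-4-one | COCOc1cc(OCOC)c2c(c1)occ(-c1cc(OC)c(OC)c(CC=C(C)C)c1O)c2=O | intermediate
10 | 2'-hydroxypiscerythrinetin, 5,7-dihydroxy-3-[2-hydroxy-4,5-dimethoxy-3-(3-methylbut-2-en-1-yl)phenyl]-4H-chromen-4-one | COc1cc(-c2coc3cc(O)cc(O)c3c2=O)c(O)c(CC=C(C)C)c1OC | target

## Step count and risks

Total step count: 4. Longest linear sequence: 4 steps (1 or 2 → 4 → 5 → 9 → 10).

**Step 3 (the proposed new coupling/Claisen cascade) is the most likely to fail.** The arylpalladium intermediate could instead undergo Heck arylation of the vinyl group of the alkoxide. Zerovalent palladium could ionise ether 7 as an allylic electrophile, with loss of isoprene or scrambling to the linear prenyl ether. The alkoxide could undergo β-vinyl elimination on palladium, or add to C-2 of the chromone. The fallback uses known chemistry only, sets out from 5 and comes back to the route at 9. Bromide 5 is borylated (B2pin2, Pd(dppf)Cl2, KOAc, dioxane, 90 °C) to 3-[4,5-dimethoxy-2-(4,4,5,5-tetramethyl-1,3,2-dioxaborolan-2-yl)phenyl]-5,7-bis(methoxymethoxy)-4H-chromen-4-one F1. F1 is oxidised with NaBO3·4H2O in THF/water at room temperature to 3-(2-hydroxy-4,5-dimethoxyphenyl)-5,7-bis(methoxymethoxy)-4H-chromen-4-one F2. The free 2'-phenol of F2 is then O-alkylated through a π-allylpalladium intermediate with tert-butyl 2-methylbut-3-en-2-yl carbonate F3 (made from 6, n-BuLi and di-tert-butyl dicarbonate) and Pd(PPh3)4 in THF at 0 °C. This gives ether 7, now isolated, and heating 7 in toluene at 110 °C gives 9.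

**Step 4 (acid deprotection next to an ortho-prenylphenol)** may give the 2,2-dimethylchroman by acid-catalysed addition of the 2'-OH to the prenyl olefin. The fallback avoids acid at the end by changing the protecting group. It sets out from 4 and comes back at 10. Compound 4 is alkylated with 2-(trimethylsilyl)ethoxymethyl chloride and NaH in DMF to 3-(2-bromo-4,5-dimethoxyphenyl)-5,7-bis{[2-(trimethylsilyl)ethoxy]methoxy}-4H-chromen-4-one F4. F4 is put through the step 3 conditions and passes through the tert-allyl aryl ether 3-[4,5-dimethoxy-2-(2-methylbut-3-en-2-yloxy)phenyl]-5,7-bis{[2-(trimethylsilyl)ethoxy]methoxy}-4H-chromen-4-one F5 and the ortho-dienone 3-[3,4-dimethoxy-5-(3-methylbut-2-en-1-yl)-6-oxocyclohexa-1,3-dien-1-yl]-5,7-bis{[2-(trimethylsilyl)ethoxy]methoxy}-4H-chromen-4-one F6. The product is 3-[2-hydroxy-4,5-dimethoxy-3-(3-methylbut-2-en-1-yl)phenyl]-5,7-bis{[2-(trimethylsilyl)ethoxy]methoxy}-4H-chromen-4-one F7. F7 is deprotected with fluoride (Bu4NF, THF/DMPU, 60 °C) under non-acidic conditions to give 10.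

**Step 2 (bis-protection)** may stall at the 7-mono-ether because the 5-OH is hydrogen-bonded to the C-4 carbonyl. The fallback protects before ring C exists. It sets out from 3 and comes back at 5. Step 1 is stopped after the BF3·Et2O stage and deoxybenzoin 3 is isolated. MOMCl and i-Pr2NEt in CH2Cl2 (0 °C → rt) etherify the two non-chelated hydroxyls to 2-(2-bromo-4,5-dimethoxyphenyl)-1-[2-hydroxy-4,6-bis(methoxymethoxy)phenyl]ethan-1-one F8. Heating F8 with N,N-dimethylformamide dimethyl acetal in toluene at 95 °C gives the enaminone 2-(2-bromo-4,5-dimethoxyphenyl)-3-(dimethylamino)-1-[2-hydroxy-4,6-bis(methoxymethoxy)phenyl]prop-2-en-1-one F9, which closes ring C through the remaining ortho hydroxyl to give 5.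

## Further compounds

F1 | step 3 | 3-[4,5-dimethoxy-2-(4,4,5,5-tetramethyl-1,3,2-dioxaborolan-2-yl)phenyl]-5,7-bis(methoxymethoxy)-4H-chromen-4-one | COCOc1cc(OCOC)c2c(c1)occ(-c1cc(OC)c(OC)cc1B1OC(C)(C)C(C)(C)O1)c2=O
F2 | step 3 | 3-(2-hydroxy-4,5-dimethoxyphenyl)-5,7-bis(methoxymethoxy)-4H-chromen-4-one | COCOc1cc(OCOC)c2c(c1)occ(-c1cc(OC)c(OC)cc1O)c2=O
F3 | step 3 | tert-butyl 2-methylbut-3-en-2-yl carbonate | C=CC(C)(C)OC(=O)OC(C)(C)C
F4 | step 4 | 3-(2-bromo-4,5-dimethoxyphenyl)-5,7-bis{[2-(trimethylsilyl)ethoxy]methoxy}-4H-chromen-4-one | C[Si](C)(C)CCOCOc1cc(OCOCC[Si](C)(C)C)c2c(c1)occ(-c1cc(OC)c(OC)cc1Br)c2=O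
F5 | step 4 | 3-[4,5-dimethoxy-2-(2-methylbut-3-en-2-yloxy)phenyl]-5,7-bis{[2-(trimethylsilyl)ethoxy]methoxy}-4H-chromen-4-one | C[Si](C)(C)CCOCOc1cc(OCOCC[Si](C)(C)C)c2c(c1)occ(-c1cc(OC)c(OC)cc1OC(C)(C)C=C)c2=O
F6 | step 4 | 3-[3,4-dimethoxy-5-(3-methylbut-2-en-1-yl)-6-oxocyclohexa-1,3-dien-1-yl]-5,7-bis{[2-(trimethylsilyl)ethoxy]methoxy}-4H-chromen-4-one | C[Si](C)(C)CCOCOc1cc(OCOCC[Si](C)(C)C)c2c(c1)occ(C1=CC(OC)=C(OC)C(CC=C(C)C)C1=O)c2=O
F7 | step 4 | 3-[2-hydroxy-4,5-dimethoxy-3-(3-methylbut-2-en-1-yl)phenyl]-5,7-bis{[2-(trimethylsilyl)ethoxy]methoxy}-4H-chromen-4-one | C[Si](C)(C)CCOCOc1cc(OCOCC[Si](C)(C)C)c2c(c1)occ(-c1cc(OC)c(OC)c(CC=C(C)C)c1O)c2=O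
F8 | step 2 | 2-(2-bromo-4,5-dimethoxyphenyl)-1-[2-hydroxy-4,6-bis(methoxymethoxy)phenyl]ethan-1-one | COCOc1cc(O)c(C(=O)Cc2cc(OC)c(OC)cc2Br)c(OCOC)c1
F9 | step 2 | 2-(2-bromo-4,5-dimethoxyphenyl)-3-(dimethylamino)-1-[2-hydroxy-4,6-bis(methoxymethoxy)phenyl]prop-2-en-1-one | COCOc1cc(O)c(C(=O)C(=CN(C)C)c2cc(OC)c(OC)cc2Br)c(OCOC)c1
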